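**Retrosynthetic overview**

1. Atom numbers (germacranolide): C1 ketone and C2=C3 lie in the furanone (ring A, its oxygen bridges C3 and C10); C4=C5 carries C15 on C4; C6–O, C7, C11=C13 and C12 form the lactone (ring B); C8 carries the ester; C9; C10 carries the C14 methyl. Target 27 ⇐ C8 methacrylation and C15–O deprotection of macrocyclic alcohol 24.
2. Key disconnection: the C7–C8 bond of the nine-membered ring (ring C: O, C3, C4, C5, C6, C7, C8, C9, C10). Enabling feature: the homoallylic alcohol C13=C11–C7–C8–OH, in which C7 is the fusion atom of rings B and C. Moving the alkene into ring B (C7=C11, C13–Br) makes C7 the γ-terminus of an allylic bromide, so CrCl2 reverses its polarity and this acceptor carbon attacks the C8 aldehyde carbon.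
3. Cyclisation substrate 22 ⇐ butenolide (ring B) by ring-closing metathesis of a 2-(bromomethyl)acrylate on the C6 carbinol; furanone (ring A) by gold-catalysed 5-endo-dig cyclisation of α′-hydroxy ynone 15.
4. 15 ⇐ Sonogashira union (C3–C4) of alkyne 7 (C10 from (R)-citramalic acid) with (Z)-vinyl iodide 13 (C6 from catalytic asymmetric alkynylation of crotonaldehyde; Z-C4=C5 from hydroxyl-directed hydroalumination–iodination).
5. Ring order: ring A (step 11) → ring B (step 14) → ring C (step 17, last).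

Key step: step 17

Remark: the ProPhenol antipode in step 6 is chosen from the known facial preference of this catalyst with enals so that the 4S carbinol results; the C6 descriptor changes from S (11–19) to R (20–27) through CIP priorities only, not by inversion; carbon building blocks are numbered, protecting-group and heteroatom reagents are named on the reagent line.

**Route**

Step 1
Reactants: 1 (R)-citramalic acid [(2R)-2-hydroxy-2-methylbutanedioic acid]
Product: 2 2-[(4R)-2,2,4-trimethyl-5-oxo-1,3-dioxolan-4-yl]acetic acid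
Conditions: 2,2-dimethoxypropane, p-TsOH (cat.), rt
Reagents that add atoms: 2,2-dimethoxypropane, COC(C)(C)OC
Why: Acid-catalysed acetalisation of the α-hydroxy acid closes the five-membered dioxolanone and leaves the β-carboxyl free (as with malic acid); the quaternary centre (future C10, R) comes from the chiral pool and is not touched.

Step 2
Reactants: 2 2-[(4R)-2,2,4-trimethyl-5-oxo-1,3-dioxolan-4-yl]acetic acid
Product: 3 (5R)-5-(2-hydroxyethyl)-2,2,5-trimethyl-1,3-dioxolan-4-one
Conditions: BH3·SMe2, THF, 0 °C → rt; aqueous work-up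
Reagents that add atoms: none
Why: Chemoselective borane reduction: the free carboxylic acid is reduced much faster than the dioxolanone ester, giving the primary alcohol that becomes C8.

Step 3
Reactants: 3 (5R)-5-(2-hydroxyethyl)-2,2,5-trimethyl-1,3-dioxolan-4-one
Product: 4 (5R)-5-{2-[(tert-butyldimethylsilyl)oxy]ethyl}-2,2,5-trimethyl-1,3-dioxolan-4-one
Conditions: TBSCl, imidazole, CH2Cl2, 0 °C
Reagents that add atoms: tert-butyldimethylsilyl chloride, CC(C)(C)[Si](C)(C)Cl
Why: Routine silylation of the primary alcohol, carried out at once so that 3 cannot lactonise onto the dioxolanone carbonyl.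

Step 4
Reactants: 4 (5R)-5-{2-[(tert-butyldimethylsilyl)oxy]ethyl}-2,2,5-trimethyl-1,3-dioxolan-4-one; 5 ethynylmagnesium bromide
Product: 7 (3RS,4R)-6-[(tert-butyldimethylsilyl)oxy]-4-methylhex-1-yne-3,4-diol, via lactol 6 (not isolated)
Conditions: i-Bu2AlH (1.1 equiv), CH2Cl2, −78 °C; then 5 (4 equiv), THF, −78 °C → rt; aq. potassium sodium tartrate
Reagents that add atoms: none
Why: One-pot partial reduction and Grignard addition: i-Bu2AlH should stop at the aluminium lactolate, which on warming opens to the α-oxy aldehyde, sheds acetone and adds the acetylide; the new carbinol centre forms without control, which is harmless because step 10 oxidises it.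

Step 5
Reactants: 8 prop-2-yn-1-ol
Product: 9 1-methoxy-4-[(prop-2-yn-1-yloxy)methyl]benzene
Conditions: NaH, 4-methoxybenzyl chloride, n-Bu4NI (cat.), THF, 0 °C → rt
Reagents that add atoms: 4-methoxybenzyl chloride, COc1ccc(CCl)cc1
Why: Williamson etherification installs the C15–O protecting group that has to last until the final step.

Step 6
Reactants: 9 1-methoxy-4-[(prop-2-yn-1-yloxy)methyl]benzene; 10 (E)-but-2-enal
Product: 11 (4S,5E)-1-[(4-methoxybenzyl)oxy]hept-5-en-2-yn-4-ol
Conditions: Me2Zn, ProPhenol ligand (10 mol %, antipode giving the 4S alcohol), Ph3P=O (20 mol %), toluene, 0 °C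
Reagents that add atoms: none
Why: Zn-ProPhenol asymmetric alkynylation of an α,β-unsaturated aldehyde: the dinuclear zinc alkynylide differentiates the aldehyde faces and should set the carbinol (future C6); the propenyl group is kept as the later metathesis partner.

Step 7
Reactants: 11 (4S,5E)-1-[(4-methoxybenzyl)oxy]hept-5-en-2-yn-4-ol
Product: 12 (2Z,4S,5E)-2-iodo-1-[(4-methoxybenzyl)oxy]hepta-2,5-dien-4-ol
Conditions: NaAlH2(OCH2CH2OCH3)2, THF, 0 °C; EtOAc; then I2, −78 °C → 0 °C
Reagents that add atoms: iodine, II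
Why: Hydroxyl-directed trans-hydroalumination of the propargylic alcohol (hydride to the proximal alkyne carbon, aluminium on the distal one) and iodinolysis with retention should give the vinyl iodide with iodine cis to C6, which fixes the Z-C4=C5 geometry.

Step 8
Reactants: 12 (2Z,4S,5E)-2-iodo-1-[(4-methoxybenzyl)oxy]hepta-2,5-dien-4-ol
Product: 13 triethyl{[(2Z,4S,5E)-2-iodo-1-[(4-methoxybenzyl)oxy]hepta-2,5-dien-4-yl]oxy}silane
Conditions: TESCl, imidazole, CH2Cl2, 0 °C
Reagents that add atoms: chlorotriethylsilane, CC[Si](Cl)(CC)CC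
Why: Routine silylation; the C6 oxygen must be masked because a free (Z)-2-en-4-yn-1-ol, and even more its ynone, would cyclise onto the alkyne to a furan.

Step 9
Reactants: 7 (3RS,4R)-6-[(tert-butyldimethylsilyl)oxy]-4-methylhex-1-yne-3,4-diol; 13 triethyl{[(2Z,4S,5E)-2-iodo-1-[(4-methoxybenzyl)oxy]hepta-2,5-dien-4-yl]oxy}silane
Product: 14 (3R,4RS,7E,9S,10E)-1-[(tert-butyldimethylsilyl)oxy]-7-{[(4-methoxybenzyl)oxy]methyl}-3-methyl-9-[(triethylsilyl)oxy]dodeca-7,10-dien-5-yne-3,4-diol
Conditions: PdCl2(PPh3)2 (5 mol %), CuI (10 mol %), Et3N, THF, rt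
Reagents that add atoms: none
Why: Sonogashira coupling of a terminal alkyne with a vinyl iodide forms C3–C4 with retention of alkene geometry and tolerates free hydroxyls, silyl ethers and the benzyl-type ether.

Step 10
Reactants: 14 (3R,4RS,7E,9S,10E)-1-[(tert-butyldimethylsilyl)oxy]-7-{[(4-methoxybenzyl)oxy]methyl}-3-methyl-9-[(triethylsilyl)oxy]dodeca-7,10-dien-5-yne-3,4-diol
Product: 15 (3R,7E,9S,10E)-1-[(tert-butyldimethylsilyl)oxy]-3-hydroxy-7-{[(4-methoxybenzyl)oxy]methyl}-3-methyl-9-[(triethylsilyl)oxy]dodeca-7,10-dien-5-yn-4-one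
Conditions: Dess–Martin periodinane, NaHCO3, CH2Cl2, 0 °C
Reagents that add atoms: none
Why: Dess–Martin oxidation of the only secondary alcohol (propargylic) gives the ynone and merges both carbinol epimers; the tertiary alcohol and the ethers are inert.

Step 11
Reactants: 15 (3R,7E,9S,10E)-1-[(tert-butyldimethylsilyl)oxy]-3-hydroxy-7-{[(4-methoxybenzyl)oxy]methyl}-3-methyl-9-[(triethylsilyl)oxy]dodeca-7,10-dien-5-yn-4-one
Product: 16 (2R)-2-{2-[(tert-butyldimethylsilyl)oxy]ethyl}-5-{(2Z,4S,5E)-1-[(4-methoxybenzyl)oxy]-4-[(triethylsilyl)oxy]hepta-2,5-dien-2-yl}-2-methylfuran-3(2H)-one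
Conditions: Ph3PAuCl (5 mol %), AgOTf (5 mol %), toluene, rt
Reagents that add atoms: none
Why: Monovalent gold activates the ynone for 5-endo-dig attack of the tertiary α′-hydroxyl on C3 followed by protodeauration (hydroxy-ynone to 3(2H)-furanone cyclisation), closing ring A; the free hydroxyl should react far faster than the silylated C6 oxygen.

Step 12
Reactants: 16 (2R)-2-{2-[(tert-butyldimethylsilyl)oxy]ethyl}-5-{(2Z,4S,5E)-1-[(4-methoxybenzyl)oxy]-4-[(triethylsilyl)oxy]hepta-2,5-dien-2-yl}-2-methylfuran-3(2H)-one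
Product: 17 (2R)-2-{2-[(tert-butyldimethylsilyl)oxy]ethyl}-5-{(2Z,4S,5E)-4-hydroxy-1-[(4-methoxybenzyl)oxy]hepta-2,5-dien-2-yl}-2-methylfuran-3(2H)-one
Conditions: HF·pyridine, pyridine, THF, 0 °C
Reagents that add atoms: none
Why: Selective desilylation: a triethylsilyl ether is cleaved by buffered HF·pyridine much faster than a primary tert-butyldimethylsilyl ether, and the buffered medium avoids solvolysis at the doubly allylic C6.

Step 13
Reactants: 17 (2R)-2-{2-[(tert-butyldimethylsilyl)oxy]ethyl}-5-{(2Z,4S,5E)-4-hydroxy-1-[(4-methoxybenzyl)oxy]hepta-2,5-dien-2-yl}-2-methylfuran-3(2H)-one; 18 2-(bromomethyl)prop-2-enoic acid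
Product: 19 (2Z,4S,5E)-2-[(5R)-5-{2-[(tert-butyldimethylsilyl)oxy]ethyl}-5-methyl-4-oxo-4,5-dihydrofuran-2-yl]-1-[(4-methoxybenzyl)oxy]hepta-2,5-dien-4-yl 2-(bromomethyl)prop-2-enoate
Conditions: DCC, DMAP (5 mol %), CH2Cl2, 0 °C
Reagents that add atoms: none
Why: Steglich esterification with retention at C6; DMAP is kept catalytic and the temperature low to limit SN2′ attack on the allylic bromide and ionisation of the doubly allylic alcohol.

Step 14
Reactants: 19 (2Z,4S,5E)-2-[(5R)-5-{2-[(tert-butyldimethylsilyl)oxy]ethyl}-5-methyl-4-oxo-4,5-dihydrofuran-2-yl]-1-[(4-methoxybenzyl)oxy]hepta-2,5-dien-4-yl 2-(bromomethyl)prop-2-enoate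
Product: 20 (5R)-3-(bromomethyl)-5-{(1Z)-2-[(5R)-5-{2-[(tert-butyldimethylsilyl)oxy]ethyl}-5-methyl-4-oxo-4,5-dihydrofuran-2-yl]-3-[(4-methoxybenzyl)oxy]prop-1-en-1-yl}furan-2(5H)-one
Conditions: second-generation Hoveyda–Grubbs catalyst (10 mol %), toluene (0.01 M), 80 °C, argon purge
Reagents that add atoms: none
Why: Ring-closing metathesis between the propenyl group and the acrylate closes the five-membered butenolide (C7=C11, ring B) with loss of propene; the trisubstituted C4=C5 and the furanone C2=C3 are too hindered and electron-poor to compete.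

Step 15
Reactants: 20 (5R)-3-(bromomethyl)-5-{(1Z)-2-[(5R)-5-{2-[(tert-butyldimethylsilyl)oxy]ethyl}-5-methyl-4-oxo-4,5-dihydrofuran-2-yl]-3-[(4-methoxybenzyl)oxy]prop-1-en-1-yl}furan-2(5H)-one
Product: 21 (5R)-3-(bromomethyl)-5-{(1Z)-2-[(5R)-5-(2-hydroxyethyl)-5-methyl-4-oxo-4,5-dihydrofuran-2-yl]-3-[(4-methoxybenzyl)oxy]prop-1-en-1-yl}furan-2(5H)-one
Conditions: 48% aq. HF, MeCN, 0 °C
Reagents that add atoms: none
Why: Acidic fluoride desilylation of the primary silyl ether; the benzyl-type ether, the allylic bromide and both unsaturated five-membered rings tolerate acid, and no base is present that could epimerise the acidic C6–H.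

Step 16
Reactants: 21 (5R)-3-(bromomethyl)-5-{(1Z)-2-[(5R)-5-(2-hydroxyethyl)-5-methyl-4-oxo-4,5-dihydrofuran-2-yl]-3-[(4-methoxybenzyl)oxy]prop-1-en-1-yl}furan-2(5H)-one
Product: 22 2-[(2R)-5-{(1Z)-1-[(2R)-4-(bromomethyl)-5-oxo-2,5-dihydrofuran-2-yl]-3-[(4-methoxybenzyl)oxy]prop-1-en-2-yl}-2-methyl-3-oxo-2,3-dihydrofuran-2-yl]acetaldehyde
Conditions: Dess–Martin periodinane, NaHCO3, CH2Cl2, 0 °C; used crude
Reagents that add atoms: none
Why: Buffered Dess–Martin oxidation gives the C8 aldehyde without a soluble base that could trigger β-elimination of the furanone oxygen from C10.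

Step 17
Reactants: 22 2-[(2R)-5-{(1Z)-1-[(2R)-4-(bromomethyl)-5-oxo-2,5-dihydrofuran-2-yl]-3-[(4-methoxybenzyl)oxy]prop-1-en-2-yl}-2-methyl-3-oxo-2,3-dihydrofuran-2-yl]acetaldehyde
Product: 24 (6R,7R,8S,10R)-8-hydroxy-15-[(4-methoxybenzyl)oxy]-1-oxo-3,10-epoxygermacra-2,4Z,11(13)-trien-12,6-olide, via allylchromium 23 (not isolated)
Conditions: CrCl2 (8 equiv), THF, rt, syringe-pump addition of 22 (final 2 mM); aq. NH4Cl
Reagents that add atoms: none
Why: Two one-electron transfers from divalent chromium turn the allylic C13–Br bond into allylchromium 23 (trivalent chromium on C13), so that C7, the β-carbon of the butenolide and normally an acceptor, becomes the nucleophilic γ-terminus and adds to the C8 aldehyde through a six-membered chair in which chromium bridges C13 and the carbonyl oxygen, the alkene moving from C7=C11 to C11=C13. The closest known reactions are the Nozaki–Hiyama and Barbier additions of α-(bromomethyl)butenolides and 2-(bromomethyl)acrylates to aldehydes, including their high-dilution medium- and large-ring versions. Ring C (O, C3, C4, C5, C6, C7, C8, C9, C10) closes by C7–C8 bond formation in a 9-exo-trig attack on the aldehyde, the carbonyl oxygen staying outside the ring. C7 is controlled by the resident C6 centre, since C8 should bond to the butenolide face opposite the C6–C5 bond and give the trans-fused lactone (H6 and H7 anti); C8 is controlled by the chair, in which the ring-fixed allyl geometry (C6 trans to C13 across C7=C11) and an equatorial aldehyde chain give the anti relation of C6 and the C8 oxygen, that is 8S. The step needs γ-regioselectivity (C7, not C13), secured by the cyclic SE2′ transition state; chemoselectivity for the aldehyde over the furanone ketone and the lactone, secured by the aldehyde preference and low basicity of allylchromium; and ring closure over oligomerisation, secured by slow addition at high dilution and by the Z-C4=C5 alkene and the two flat rings, which fold the chain.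

Step 18
Reactants: 24 (6R,7R,8S,10R)-8-hydroxy-15-[(4-methoxybenzyl)oxy]-1-oxo-3,10-epoxygermacra-2,4Z,11(13)-trien-12,6-olide; 25 methacrylic anhydride
Product: 26 15-O-(4-methoxybenzyl)goyazensolide
Conditions: Et3N, DMAP (cat.), CH2Cl2, 0 °C → rt
Reagents that add atoms: none
Why: DMAP-catalysed acylation of the secondary C8 alcohol with the anhydride proceeds with retention and under conditions mild enough for the α-methylene lactone.

Step 19
Reactants: 26 15-O-(4-methoxybenzyl)goyazensolide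
Product: 27 goyazensolide
Conditions: DDQ, CH2Cl2/pH 7 buffer, 0 °C → rt
Reagents that add atoms: none
Why: Oxidative cleavage of the 4-methoxybenzyl ether by DDQ (benzylic hydride abstraction, hydrolysis of the hemiacetal) is neutral and should spare the two Michael acceptors, the esters and the furanone.

**Compound list**

1 | (R)-citramalic acid | C[C@@](O)(CC(=O)O)C(=O)O | starting material
2 | 2-[(4R)-2,2,4-trimethyl-5-oxo-1,3-dioxolan-4-yl]acetic acid | C[C@]1(CC(=O)O)OC(C)(C)OC1=O | intermediate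
3 | (5R)-5-(2-hydroxyethyl)-2,2,5-trimethyl-1,3-dioxolan-4-one | C[C@]1(CCO)OC(C)(C)OC1=O | intermediate
4 | (5R)-5-{2-[(tert-butyldimethylsilyl)oxy]ethyl}-2,2,5-trimethyl-1,3-dioxolan-4-one | C[C@]1(CCO[Si](C)(C)C(C)(C)C)OC(C)(C)OC1=O | intermediate
5 | ethynylmagnesium bromide | C#C[Mg]Br | starting material
6 | (5R)-5-{2-[(tert-butyldimethylsilyl)oxy]ethyl}-2,2,5-trimethyl-1,3-dioxolan-4-ol (lactol, present as its aluminium alkoxide) | C[C@]1(CCO[Si](C)(C)C(C)(C)C)OC(C)(C)OC1O | intermediate
7 | (3RS,4R)-6-[(tert-butyldimethylsilyl)oxy]-4-methylhex-1-yne-3,4-diol | C#CC(O)[C@](C)(O)CCO[Si](C)(C)C(C)(C)C | intermediate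
8 | prop-2-yn-1-ol | C#CCO | starting material
9 | 1-methoxy-4-[(prop-2-yn-1-yloxy)methyl]benzene | C#CCOCc1ccc(OC)cc1 | intermediate
10 | (E)-but-2-enal | C/C=C/C=O | starting material
11 | (4S,5E)-1-[(4-methoxybenzyl)oxy]hept-5-en-2-yn-4-ol | C/C=C/[C@H](O)C#CCOCc1ccc(OC)cc1 | intermediate
12 | (2Z,4S,5E)-2-iodo-1-[(4-methoxybenzyl)oxy]hepta-2,5-dien-4-ol | C/C=C/[C@H](O)/C=C(\I)COCc1ccc(OC)cc1 | intermediate
13 | triethyl{[(2Z,4S,5E)-2-iodo-1-[(4-methoxybenzyl)oxy]hepta-2,5-dien-4-yl]oxy}silane | C/C=C/[C@H](O[Si](CC)(CC)CC)/C=C(\I)COCc1ccc(OC)cc1 | intermediate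
14 | (3R,4RS,7E,9S,10E)-1-[(tert-butyldimethylsilyl)oxy]-7-{[(4-methoxybenzyl)oxy]methyl}-3-methyl-9-[(triethylsilyl)oxy]dodeca-7,10-dien-5-yne-3,4-diol | C/C=C/[C@H](O[Si](CC)(CC)CC)/C=C(\C#CC(O)[C@](C)(O)CCO[Si](C)(C)C(C)(C)C)COCc1ccc(OC)cc1 | intermediate
15 | (3R,7E,9S,10E)-1-[(tert-butyldimethylsilyl)oxy]-3-hydroxy-7-{[(4-methoxybenzyl)oxy]methyl}-3-methyl-9-[(triethylsilyl)oxy]dodeca-7,10-dien-5-yn-4-one | C/C=C/[C@H](O[Si](CC)(CC)CC)/C=C(\C#CC(=O)[C@](C)(O)CCO[Si](C)(C)C(C)(C)C)COCc1ccc(OC)cc1 | intermediate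
16 | (2R)-2-{2-[(tert-butyldimethylsilyl)oxy]ethyl}-5-{(2Z,4S,5E)-1-[(4-methoxybenzyl)oxy]-4-[(triethylsilyl)oxy]hepta-2,5-dien-2-yl}-2-methylfuran-3(2H)-one | C/C=C/[C@H](O[Si](CC)(CC)CC)/C=C(\C1=CC(=O)[C@@](C)(CCO[Si](C)(C)C(C)(C)C)O1)COCc1ccc(OC)cc1 | intermediate
17 | (2R)-2-{2-[(tert-butyldimethylsilyl)oxy]ethyl}-5-{(2Z,4S,5E)-4-hydroxy-1-[(4-methoxybenzyl)oxy]hepta-2,5-dien-2-yl}-2-methylfuran-3(2H)-one | C/C=C/[C@H](O)/C=C(\C1=CC(=O)[C@@](C)(CCO[Si](C)(C)C(C)(C)C)O1)COCc1ccc(OC)cc1 | intermediate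
18 | 2-(bromomethyl)prop-2-enoic acid | C=C(CBr)C(=O)O | starting material
19 | (2Z,4S,5E)-2-[(5R)-5-{2-[(tert-butyldimethylsilyl)oxy]ethyl}-5-methyl-4-oxo-4,5-dihydrofuran-2-yl]-1-[(4-methoxybenzyl)oxy]hepta-2,5-dien-4-yl 2-(bromomethyl)prop-2-enoate | C/C=C/[C@H](OC(=O)C(=C)CBr)/C=C(\C1=CC(=O)[C@@](C)(CCO[Si](C)(C)C(C)(C)C)O1)COCc1ccc(OC)cc1 | intermediate
20 | (5R)-3-(bromomethyl)-5-{(1Z)-2-[(5R)-5-{2-[(tert-butyldimethylsilyl)oxy]ethyl}-5-methyl-4-oxo-4,5-dihydrofuran-2-yl]-3-[(4-methoxybenzyl)oxy]prop-1-en-1-yl}furan-2(5H)-one | BrCC1=C[C@@H](/C=C(\C2=CC(=O)[C@@](C)(CCO[Si](C)(C)C(C)(C)C)O2)COCc2ccc(OC)cc2)OC1=O | intermediate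
21 | (5R)-3-(bromomethyl)-5-{(1Z)-2-[(5R)-5-(2-hydroxyethyl)-5-methyl-4-oxo-4,5-dihydrofuran-2-yl]-3-[(4-methoxybenzyl)oxy]prop-1-en-1-yl}furan-2(5H)-one | BrCC1=C[C@@H](/C=C(\C2=CC(=O)[C@@](C)(CCO)O2)COCc2ccc(OC)cc2)OC1=O | intermediate
22 | 2-[(2R)-5-{(1Z)-1-[(2R)-4-(bromomethyl)-5-oxo-2,5-dihydrofuran-2-yl]-3-[(4-methoxybenzyl)oxy]prop-1-en-2-yl}-2-methyl-3-oxo-2,3-dihydrofuran-2-yl]acetaldehyde | BrCC1=C[C@@H](/C=C(\C2=CC(=O)[C@@](C)(CC=O)O2)COCc2ccc(OC)cc2)OC1=O | intermediate
23 | allylchromium dichloride derived from 22 (trivalent chromium on C13 in place of bromine) | Cl[Cr](Cl)CC1=C[C@@H](/C=C(\C2=CC(=O)[C@@](C)(CC=O)O2)COCc2ccc(OC)cc2)OC1=O | intermediate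
24 | (6R,7R,8S,10R)-8-hydroxy-15-[(4-methoxybenzyl)oxy]-1-oxo-3,10-epoxygermacra-2,4Z,11(13)-trien-12,6-olide | O[C@H]1C[C@@]2(C)OC(=CC2=O)/C(COCc3ccc(OC)cc3)=C\[C@H]2OC(=O)C(=C)[C@H]12 | intermediate
25 | methacrylic anhydride | CC(=C)C(=O)OC(=O)C(C)=C | starting material
26 | 15-O-(4-methoxybenzyl)goyazensolide | C=C(C)C(=O)O[C@H]1C[C@@]2(C)OC(=CC2=O)/C(COCc3ccc(OC)cc3)=C\[C@H]2OC(=O)C(=C)[C@H]12 | intermediate
27 | goyazensolide | C=C(C)C(=O)O[C@H]1C[C@@]2(C)OC(=CC2=O)/C(CO)=C\[C@H]2OC(=O)C(=C)[C@H]12 | target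

**Step count and risks**

Total step count: 19. Longest linear sequence: 15 steps (steps 1–4, then 9–19; the branch through steps 5–8 is equally long).

Steps most likely to fail:

1. Step 17 (ring closure). The strain of the forming nine-membered ring may outweigh the chair preference, so the aldehyde could add through the alternative chair with its chain axial and deliver the wrong configuration at C8; intermolecular allylation would compete if dilution is insufficient. The fallback sets out from 22 and comes back at 26. The cyclisation would still be run and its product of opposite C8 configuration, (6R,7R,8R,10R)-8-epi alcohol F1, carried on. The C8 centre would then be corrected in the acylation itself: a Mitsunobu esterification of F1 with methacrylic acid (PPh3, diisopropyl azodicarboxylate, toluene, 0 °C) installs the methacrylate with inversion and gives 26, so step 18 is replaced by an invertive instead of a retentive ester formation.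

2. Step 14 (butenolide metathesis). The ruthenium carbene may be lost to the reactive allylic bromide before the slow closure onto the 1,1-disubstituted acrylate takes place, and the doubly allylic ester may rearrange on prolonged heating. The fallback sets out from 17 and comes back at 20; it introduces the bromide only after ring closure. Commercial ethyl 2-(hydroxymethyl)prop-2-enoate would be silylated (TESCl, imidazole, CH2Cl2) to ethyl 2-{[(triethylsilyl)oxy]methyl}prop-2-enoate F2, and the ethyl ester cleaved under neutral conditions (Me3SnOH, 1,2-dichloroethane, 70 °C) to 2-{[(triethylsilyl)oxy]methyl}prop-2-enoic acid F3. Steglich esterification of 17 with F3 (DCC, DMAP, CH2Cl2, 0 °C) would give the silyloxymethyl acrylate F4. Ring-closing metathesis without any allylic halide (second-generation Grubbs catalyst, CH2Cl2, 40 °C) would give the silyloxymethyl butenolide F5. The primary allylic triethylsilyl ether would be removed selectively (HF·pyridine, pyridine, THF, −10 °C) to the hydroxymethyl butenolide F6, and an Appel reaction (CBr4, PPh3, CH2Cl2, 0 °C) would convert F6 into 20.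

3. Step 12 (selective desilylation). The primary tert-butyldimethylsilyl ether may be lost together with the triethylsilyl ether (over-deprotection), because primary silyl ethers are themselves fairly labile. The fallback sets out from 16 and comes back at 17; it replaces selective cleavage by selective protection. Both silyl groups would be removed (HF·pyridine, THF, rt) to give the furanone diol F7, and the unhindered primary hydroxyl would then be re-silylated in preference to the hindered doubly allylic secondary one (TBSCl 1.05 equiv, imidazole, CH2Cl2, −20 °C) to give 17.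

**Further compounds**

F1 | step 17 | (6R,7R,8R,10R)-8-hydroxy-15-[(4-methoxybenzyl)oxy]-1-oxo-3,10-epoxygermacra-2,4Z,11(13)-trien-12,6-olide (8-epi alcohol) | O[C@@H]1C[C@@]2(C)OC(=CC2=O)/C(COCc3ccc(OC)cc3)=C\[C@H]2OC(=O)C(=C)[C@H]12
F2 | step 14 | ethyl 2-{[(triethylsilyl)oxy]methyl}prop-2-enoate | CCOC(=O)C(=C)CO[Si](CC)(CC)CC
F3 | step 14 | 2-{[(triethylsilyl)oxy]methyl}prop-2-enoic acid | OC(=O)C(=C)CO[Si](CC)(CC)CC
F4 | step 14 | (2Z,4S,5E)-2-[(5R)-5-{2-[(tert-butyldimethylsilyl)oxy]ethyl}-5-methyl-4-oxo-4,5-dihydrofuran-2-yl]-1-[(4-methoxybenzyl)oxy]hepta-2,5-dien-4-yl 2-{[(triethylsilyl)oxy]methyl}prop-2-enoate | C/C=C/[C@H](OC(=O)C(=C)CO[Si](CC)(CC)CC)/C=C(\C1=CC(=O)[C@@](C)(CCO[Si](C)(C)C(C)(C)C)O1)COCc1ccc(OC)cc1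
F5 | step 14 | (5R)-5-{(1Z)-2-[(5R)-5-{2-[(tert-butyldimethylsilyl)oxy]ethyl}-5-methyl-4-oxo-4,5-dihydrofuran-2-yl]-3-[(4-methoxybenzyl)oxy]prop-1-en-1-yl}-3-{[(triethylsilyl)oxy]methyl}furan-2(5H)-one | CC[Si](CC)(CC)OCC1=C[C@@H](/C=C(\C2=CC(=O)[C@@](C)(CCO[Si](C)(C)C(C)(C)C)O2)COCc2ccc(OC)cc2)OC1=O
F6 | step 14 | (5R)-5-{(1Z)-2-[(5R)-5-{2-[(tert-butyldimethylsilyl)oxy]ethyl}-5-methyl-4-oxo-4,5-dihydrofuran-2-yl]-3-[(4-methoxybenzyl)oxy]prop-1-en-1-yl}-3-(hydroxymethyl)furan-2(5H)-one | OCC1=C[C@@H](/C=C(\C2=CC(=O)[C@@](C)(CCO[Si](C)(C)C(C)(C)C)O2)COCc2ccc(OC)cc2)OC1=O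
F7 | step 12 | (2R)-5-{(2Z,4S,5E)-4-hydroxy-1-[(4-methoxybenzyl)oxy]hepta-2,5-dien-2-yl}-2-(2-hydroxyethyl)-2-methylfuran-3(2H)-one | C/C=C/[C@H](O)/C=C(\C1=CC(=O)[C@@](C)(CCO)O1)COCc1ccc(OC)cc1
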